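**Retrosynthetic overview**
1. Locants: C1 = oxirane carbon carrying C7H2OBz, C2/C3 = acetoxy carbons, C4/C5 = carbinol carbons, C6 = oxirane CH. The plan rests on one feature of the cyclohexane ring. The oxirane oxygen on C1 and the hydroxyl oxygen on C4 lie on the same face, 1,4 to each other, with C6 and C5 between them. An O–O bridge across C1 and C4 leaves this pattern once each oxygen has been handed to its neighbouring carbon.
2. 16 ⇐ water at C5 (inversion) on the syn-1,6:4,5-bis-epoxide diacetate 15 ⇐ O–O isomerisation of the 2,3-dioxabicyclo[2.2.2]oct-5-ene 12 ⇐ singlet-oxygen [4+2] on the diene C1=C6–C5=C4 of 11 (trans C2-OH / C3-OTBS).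
3. 11 ⇐ C1–C7 Stille hydroxymethylation and O7-benzoylation of bromodienol 7 ⇐ cis-diol 1. The C2 inversion is run with C4=C5 temporarily saturated, because an activated cyclohexadienol would collapse to an arene.
4. Ring order: carbocycle purchased → 1,2-dioxine ring (step 9) → both oxiranes at once (step 10) → 4,5-oxirane opened (step 13).

Key step: step 9

Remark (convention and one assumption): target locants are used for all intermediates; "lower face" is the face of the oxirane oxygen of 16 and "upper face" that of C7; diol 1, sold as a buffered aqueous suspension, is assumed to be extracted and used without storage.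

Step 1
Reactants: 1 (1S,2S)-3-bromocyclohexa-3,5-diene-1,2-diol
Product: 2 (1S,2S)-3-bromocyclohex-3-ene-1,2-diol
Conditions: KO2CN=NCO2K, AcOH, MeOH, 0 °C → rt
Reagents that add atoms: none
Why: Diimide reduction: HN=NH made in situ delivers H2 concertedly to the unhindered disubstituted C4=C5 bond, the bromine-bearing C1=C6 bond is spared for steric and electronic reasons, and taking the diene apart here allows C2 to be activated in step 3 without aromatisation; no stereocentre is touched.

Step 2
Reactants: 2 (1S,2S)-3-bromocyclohex-3-ene-1,2-diol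
Product: 3 (1S,6S)-2-bromo-6-[(tert-butyldimethylsilyl)oxy]cyclohex-2-en-1-ol (C3-OTBS and C2-OH both on the upper face)
Conditions: TBSCl (1.05 equiv), imidazole, DMF, −10 → 0 °C
Reagents that add atoms: tert-butyldimethylsilyl chloride, CC(C)(C)[Si](C)(C)Cl
Why: Sterically controlled monosilylation: the bulky chlorosilane should take the C3 hydroxyl, which is flanked by a CH2, in preference to the C2 hydroxyl, which is crowded by the vinylic bromine.

Step 3
Reactants: 3 (1S,6S)-2-bromo-6-[(tert-butyldimethylsilyl)oxy]cyclohex-2-en-1-ol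
Product: 4 (1R,6S)-2-bromo-6-[(tert-butyldimethylsilyl)oxy]cyclohex-2-en-1-yl 4-nitrobenzoate (C2-O lower face, C3-O upper face)
Conditions: 4-O2NC6H4CO2H, PPh3, DIAD, THF, 0 °C → rt
Reagents that add atoms: 4-nitrobenzoic acid, O=C(O)c1ccc(cc1)[N+](=O)[O-]
Why: Mitsunobu inversion: the C2 oxyphosphonium ion is displaced by the carboxylate in an SN2 process from the lower face, anti to the leaving group and to the neighbouring silyl ether, which sets the trans C2/C3 relationship of the target, and the vinylic bromine discourages SN2′ attack at C6.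

Step 4
Reactants: 4 (1R,6S)-2-bromo-6-[(tert-butyldimethylsilyl)oxy]cyclohex-2-en-1-yl 4-nitrobenzoate
Product: 5 (1R,6S)-2,4-dibromo-6-[(tert-butyldimethylsilyl)oxy]cyclohex-2-en-1-yl 4-nitrobenzoate (bromine on target C5, both epimers, used crude)
Conditions: NBS (1.1 equiv), AIBN (cat.), PhCF3, 85 °C
Reagents that add atoms: N-bromosuccinimide, O=C1CCC(=O)N1Br
Why: Wohl–Ziegler allylic bromination: the C5 methylene holds the only unencumbered allylic C–H bonds, the other allylic hydrogen (C2–H) is deactivated towards the electrophilic bromine atom by its acyloxy group, and the new C5 centre is erased in the next step.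

Step 5
Reactants: 5 (1R,6S)-2,4-dibromo-6-[(tert-butyldimethylsilyl)oxy]cyclohex-2-en-1-yl 4-nitrobenzoate
Product: 6 (1R,6S)-2-bromo-6-[(tert-butyldimethylsilyl)oxy]cyclohexa-2,4-dien-1-yl 4-nitrobenzoate
Conditions: DBU, THF, 0 °C → rt
Reagents that add atoms: none
Why: E2 dehydrobromination: the C4 methylene offers an antiperiplanar hydrogen to either C5 epimer, while in the trans series C2–O/C3–H and C3–O/C2–H are syn pairs, so no anti-elimination towards an arene is available.

Step 6
Reactants: 6 (1R,6S)-2-bromo-6-[(tert-butyldimethylsilyl)oxy]cyclohexa-2,4-dien-1-yl 4-nitrobenzoate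
Product: 7 (1R,6S)-2-bromo-6-[(tert-butyldimethylsilyl)oxy]cyclohexa-2,4-dien-1-ol
Conditions: K2CO3 (cat.), MeOH, 0 °C
Reagents that add atoms: none
Why: Base-catalysed transesterification: the activated 4-nitrobenzoate is cleaved quickly at low temperature, the acid-sensitive dienol tolerates mild base, and the short contact time limits a 1,2-silyl shift, which would in any case be uphill towards the more hindered C2 oxygen.

Step 7
Reactants: 7 (1R,6S)-2-bromo-6-[(tert-butyldimethylsilyl)oxy]cyclohexa-2,4-dien-1-ol; 8 (tributylstannyl)methanol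
Product: 9 (1S,6S)-6-[(tert-butyldimethylsilyl)oxy]-2-(hydroxymethyl)cyclohexa-2,4-dien-1-ol
Conditions: Pd(PPh3)4 (5 mol %), 1,4-dioxane, 80 °C, Ar, dark
Reagents that add atoms: (tributylstannyl)methanol, CCCC[Sn](CCCC)(CCCC)CO
Why: Migita–Kosugi–Stille coupling: the dienyl C1–Br bond adds readily to Pd(0), the oxygen-bearing CH2 group is transferred in preference to butyl, and the neutral medium leaves both stereocentres and the silyl ether alone.

Step 8
Reactants: 9 (1S,6S)-6-[(tert-butyldimethylsilyl)oxy]-2-(hydroxymethyl)cyclohexa-2,4-dien-1-ol; 10 benzoyl chloride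
Product: 11 [(5S,6S)-5-[(tert-butyldimethylsilyl)oxy]-6-hydroxycyclohexa-1,3-dien-1-yl]methyl benzoate
Conditions: BzCl (1.05 equiv), pyridine, CH2Cl2, −30 °C
Reagents that add atoms: benzoyl chloride, O=C(Cl)c1ccccc1
Why: Selective O-acylation: the primary allylic C7 hydroxyl reacts far faster than the secondary C2 hydroxyl, which is wedged between the C1 branch and the silyl ether, and the primary ester is also the thermodynamic position should any acyl shift occur.

Step 9
Reactants: 11 [(5S,6S)-5-[(tert-butyldimethylsilyl)oxy]-6-hydroxycyclohexa-1,3-dien-1-yl]methyl benzoate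
Product: 12 [(1R,4R,7R,8R)-8-[(tert-butyldimethylsilyl)oxy]-7-hydroxy-2,3-dioxabicyclo[2.2.2]oct-5-en-1-yl]methyl benzoate (peroxide bridge C1–O–O–C4 on the lower face, syn to C2-OH, anti to C3-OTBS)
Conditions: O2, TPP (cat.), hν (vis), CH2Cl2, −20 °C
Reagents that add atoms: dioxygen, O=O
Why: Sensitised singlet oxygen serves as the 2π component of a concerted suprafacial [π4s+π2s] cycloaddition to the ring-locked s-cis diene C1=C6–C5=C4, the classical endoperoxide synthesis from cyclohexa-1,3-dienes. The only ring closed is the six-membered 3,6-dihydro-1,2-dioxine C1–O–O–C4–C5=C6, formed by making C1–O and C4–O in the same event, which bridges the carbocycle to a 2,3-dioxabicyclo[2.2.2]oct-5-ene. C1 and C4 are created together and are coupled, since a two-atom bridge can span only one face, so one facial decision fixes both. That facial decision is the selectivity required: allylic A(1,2) strain with the C1 side chain should hold the C2 hydroxyl pseudoaxial on the lower face, where it can hydrogen-bond to the negatively polarised incoming oxygen (hydroxy-directed photooxygenation, best expressed in a non-polar, non-hydrogen-bonding solvent), and the trans relationship then places the bulky C3 silyl ether pseudoaxial on the upper face directly over C4. No regiochemical question arises with a symmetrical dienophile, and the Schenck ene pathway at C7–H, C2–H or C3–H should be outrun by cycloaddition to the planar diene; low temperature and the absence of base protect the peroxide and its C4–H from Kornblum–DeLaMare cleavage.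

Step 10
Reactants: 12 [(1R,4R,7R,8R)-8-[(tert-butyldimethylsilyl)oxy]-7-hydroxy-2,3-dioxabicyclo[2.2.2]oct-5-en-1-yl]methyl benzoate
Product: 13 [(1R,2R,3R,4R,5S,6S)-3-[(tert-butyldimethylsilyl)oxy]-2-hydroxy-1,6:4,5-diepoxycyclohexyl]methyl benzoate (both oxiranes on the lower face)
Conditions: Co(TPP) (5 mol %), CH2Cl2, 0 °C → rt
Reagents that add atoms: none
Why: Cobalt(II)-porphyrin-catalysed endoperoxide → syn-bis-epoxide isomerisation: electron transfer breaks the O–O bond, and the oxygen on C1 closes onto C6 while that on C4 closes onto C5 (two 3-exo closures), so C6 and C5 are set on the lower face because both oxygens are already anchored there, and the C2 hydroxyl, being cis to the 1,6-oxirane, cannot start a Payne shift.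

Step 11
Reactants: 13 [(1R,2R,3R,4R,5S,6S)-3-[(tert-butyldimethylsilyl)oxy]-2-hydroxy-1,6:4,5-diepoxycyclohexyl]methyl benzoate
Product: 14 [(1R,2R,3R,4S,5S,6S)-2,3-dihydroxy-1,6:4,5-diepoxycyclohexyl]methyl benzoate
Conditions: TBAF, AcOH (1:1), THF, 0 °C → rt
Reagents that add atoms: none
Why: Fluoride desilylation buffered with acetic acid: the near-neutral medium prevents build-up of the C3 alkoxide, which is trans to the 4,5-oxirane and could otherwise undergo Payne migration, and it leaves the benzoate and both oxiranes intact.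

Step 12
Reactants: 14 [(1R,2R,3R,4S,5S,6S)-2,3-dihydroxy-1,6:4,5-diepoxycyclohexyl]methyl benzoate
Product: 15 [(1S,2R,3S,4R,5S,6S)-2,3-diacetoxy-1,6:4,5-diepoxycyclohexyl]methyl benzoate
Conditions: Ac2O, pyridine, DMAP (cat.), CH2Cl2, 0 °C → rt
Reagents that add atoms: acetic anhydride, CC(=O)OC(C)=O
Why: DMAP-catalysed acetylation: the acylpyridinium reagent is reactive enough for the hindered C2 hydroxyl next to the quaternary C1, and the weak bases present do not disturb oxiranes or configuration.

Step 13
Reactants: 15 [(1S,2R,3S,4R,5S,6S)-2,3-diacetoxy-1,6:4,5-diepoxycyclohexyl]methyl benzoate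
Product: 16 [(1S,2R,3S,4R,5R,6S)-2,3-diacetoxy-4,5-dihydroxy-7-oxabicyclo[4.1.0]heptan-1-yl]methyl benzoate (target)
Conditions: HClO4 (cat.), THF–H2O, 0 °C → rt
Reagents that add atoms: water, O
Why: Acid-catalysed anti (SN2-like) epoxide hydrolysis with a non-nucleophilic counter-ion: the disubstituted 4,5-oxirane is the more basic and less shielded one (the 1,6-oxirane is trisubstituted, sits between two acyloxy-bearing carbons and is covered on its upper face by C7), and water should enter at C5 from the upper face because the rear of C4 is flanked by the upper-face C3 acetoxy group and feels its stronger inductive pull while the rear of C5 is flanked only by C6–H, so C5 is inverted, C4 keeps its lower-face oxygen and the all-trans C2–C5 array results.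

**Compound list**
1 | (1S,2S)-3-bromocyclohexa-3,5-diene-1,2-diol | O[C@H]1C=CC=C(Br)[C@H]1O | starting material
2 | (1S,2S)-3-bromocyclohex-3-ene-1,2-diol | O[C@H]1CCC=C(Br)[C@H]1O | intermediate
3 | (1S,6S)-2-bromo-6-[(tert-butyldimethylsilyl)oxy]cyclohex-2-en-1-ol | CC(C)(C)[Si](C)(C)O[C@H]1CCC=C(Br)[C@H]1O | intermediate
4 | (1R,6S)-2-bromo-6-[(tert-butyldimethylsilyl)oxy]cyclohex-2-en-1-yl 4-nitrobenzoate | CC(C)(C)[Si](C)(C)O[C@H]1CCC=C(Br)[C@@H]1OC(=O)c1ccc(cc1)[N+](=O)[O-] | intermediate
5 | (1R,6S)-2,4-dibromo-6-[(tert-butyldimethylsilyl)oxy]cyclohex-2-en-1-yl 4-nitrobenzoate (epimers at the CHBr carbon) | CC(C)(C)[Si](C)(C)O[C@H]1CC(Br)C=C(Br)[C@@H]1OC(=O)c1ccc(cc1)[N+](=O)[O-] | intermediate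
6 | (1R,6S)-2-bromo-6-[(tert-butyldimethylsilyl)oxy]cyclohexa-2,4-dien-1-yl 4-nitrobenzoate | CC(C)(C)[Si](C)(C)O[C@H]1C=CC=C(Br)[C@@H]1OC(=O)c1ccc(cc1)[N+](=O)[O-] | intermediate
7 | (1R,6S)-2-bromo-6-[(tert-butyldimethylsilyl)oxy]cyclohexa-2,4-dien-1-ol | CC(C)(C)[Si](C)(C)O[C@H]1C=CC=C(Br)[C@@H]1O | intermediate
8 | (tributylstannyl)methanol | CCCC[Sn](CCCC)(CCCC)CO | starting material
9 | (1S,6S)-6-[(tert-butyldimethylsilyl)oxy]-2-(hydroxymethyl)cyclohexa-2,4-dien-1-ol | CC(C)(C)[Si](C)(C)O[C@H]1C=CC=C(CO)[C@@H]1O | intermediate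
10 | benzoyl chloride | O=C(Cl)c1ccccc1 | starting material
11 | [(5S,6S)-5-[(tert-butyldimethylsilyl)oxy]-6-hydroxycyclohexa-1,3-dien-1-yl]methyl benzoate | CC(C)(C)[Si](C)(C)O[C@H]1C=CC=C(COC(=O)c2ccccc2)[C@@H]1O | intermediate
12 | [(1R,4R,7R,8R)-8-[(tert-butyldimethylsilyl)oxy]-7-hydroxy-2,3-dioxabicyclo[2.2.2]oct-5-en-1-yl]methyl benzoate | CC(C)(C)[Si](C)(C)O[C@H]1[C@H]2C=C[C@@](OO2)(COC(=O)c3ccccc3)[C@@H]1O | intermediate
13 | [(1R,2R,3R,4R,5S,6S)-3-[(tert-butyldimethylsilyl)oxy]-2-hydroxy-1,6:4,5-diepoxycyclohexyl]methyl benzoate | CC(C)(C)[Si](C)(C)O[C@H]1[C@@H]2O[C@@H]2[C@@H]2O[C@]2(COC(=O)c2ccccc2)[C@@H]1O | intermediate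
14 | [(1R,2R,3R,4S,5S,6S)-2,3-dihydroxy-1,6:4,5-diepoxycyclohexyl]methyl benzoate | O[C@H]1[C@@H]2O[C@@H]2[C@@H]2O[C@]2(COC(=O)c2ccccc2)[C@@H]1O | intermediate
15 | [(1S,2R,3S,4R,5S,6S)-2,3-diacetoxy-1,6:4,5-diepoxycyclohexyl]methyl benzoate | CC(=O)O[C@H]1[C@@H]2O[C@@H]2[C@@H]2O[C@]2(COC(=O)c2ccccc2)[C@@H]1OC(C)=O | intermediate
16 | [(1S,2R,3S,4R,5R,6S)-2,3-diacetoxy-4,5-dihydroxy-7-oxabicyclo[4.1.0]heptan-1-yl]methyl benzoate | CC(=O)O[C@H]1[C@H](O)[C@@H](O)[C@@H]2O[C@]2(COC(=O)c2ccccc2)[C@@H]1OC(C)=O | target

**Total step count:** 13. **Longest linear sequence:** 13 (1 → 16).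

**Steps most likely to fail**

Step 13 – loss of regiocontrol in the oxirane opening. Water may enter at C4. The C3 acetate carbonyl may attack C4 anchimerically, which would invert C4 instead of C5 and scramble the acetates. The benzoate may assist opening of the 1,6-oxirane at C6.
- The fallback sets out from 13 and comes back at 16.
- It moves the hydrolysis ahead of the silyl/acetyl exchange, so that C3 carries a group that cannot participate and that screens the upper face of C4.
- Acetylation of the C2 hydroxyl (Ac2O, pyridine, DMAP) should give the 2-O-acetyl-3-O-silyl bis-epoxide F1.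
- Mild Lewis-acid-catalysed hydrolysis (Er(OTf)3 cat., MeCN–H2O) should give the 3-O-silyl 4,5-diol F2.
- Chloroacetic anhydride/pyridine caps both new hydroxyls as the 4,5-bis(chloroacetate) F3.
- An acidic fluoride source (Et3N·3HF, MeCN), chosen to suppress acyl shifts, frees the C3 alcohol F4.
- Ac2O/pyridine gives the 2,3-diacetate 4,5-bis(chloroacetate) F5.
- DABCO in EtOH removes the chloroacetates selectively in the presence of acetates, benzoate and oxirane to give 16.

Step 9 – insufficient facial discrimination (addition of oxygen on the upper face) or diversion into the ene pathway.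
- The fallback sets out from 11 and comes back at 13, bypassing 12.
- It replaces the cycloaddition by two hydroxyl-directed epoxidations, both steered by the lower-face C2 hydroxyl.
- VO(acac)2/t-BuOOH in CH2Cl2 at 0 °C should first epoxidise the allylic C1=C6 bond syn to the hydroxyl, giving the lower-face 1,6-mono-epoxide F6.
- Further oxidant at room temperature should deliver oxygen to the homoallylic C4=C5 bond on the same face, which is also the face away from the C3 silyl ether, giving 13.

Step 4 – unselective hydrogen abstraction, over-bromination, or loss of the silyl ether through adventitious HBr.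
- The fallback sets out from 2 and comes back at 7.
- It carries both oxygens as electron-poor esters through the radical stage and installs the silyl ether only on the finished diene.
- Mitsunobu reaction of the free diol 2 with 4-nitrobenzoic acid, in which only the allylic C2 oxyphosphonium ion is displaced, should give the trans hydroxy 4-nitrobenzoate F7.
- Ac2O/pyridine gives the mixed acetate 4-nitrobenzoate diester F8.
- NBS/AIBN gives the C5 allylic bromide diester F9.
- DBU gives the bromodiene diester F10.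
- K2CO3/MeOH gives the trans-bromodiene diol F11.
- TBSCl/imidazole at low temperature silylates the less hindered C3 hydroxyl to give 7.

**Further compounds**
F1 | step 13 | 2-O-acetyl-3-O-silyl bis-epoxide: [2-acetoxy-3-(tert-butyldimethylsilyloxy)-1,6:4,5-diepoxycyclohexyl]methyl benzoate, oxiranes and C2-O lower face, C3-O upper face | CC(C)(C)[Si](C)(C)O[C@H]1[C@@H]2O[C@@H]2[C@@H]2O[C@]2(COC(=O)c2ccccc2)[C@@H]1OC(C)=O
F2 | step 13 | 3-O-silyl 4,5-diol: target skeleton with C3-OTBS in place of C3-OAc | CC(C)(C)[Si](C)(C)O[C@H]1[C@H](O)[C@@H](O)[C@@H]2O[C@]2(COC(=O)c2ccccc2)[C@@H]1OC(C)=O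
F3 | step 13 | 4,5-bis(chloroacetate) of F2 | CC(C)(C)[Si](C)(C)O[C@H]1[C@H](OC(=O)CCl)[C@@H](OC(=O)CCl)[C@@H]2O[C@]2(COC(=O)c2ccccc2)[C@@H]1OC(C)=O
F4 | step 13 | C3 alcohol: 2-acetate 4,5-bis(chloroacetate) with free C3-OH | O[C@H]1[C@H](OC(=O)CCl)[C@@H](OC(=O)CCl)[C@@H]2O[C@]2(COC(=O)c2ccccc2)[C@@H]1OC(C)=O
F5 | step 13 | 2,3-diacetate 4,5-bis(chloroacetate) | CC(=O)O[C@H]1[C@H](OC(=O)CCl)[C@@H](OC(=O)CCl)[C@@H]2O[C@]2(COC(=O)c2ccccc2)[C@@H]1OC(C)=O
F6 | step 9 | lower-face 1,6-mono-epoxide with C4=C5 retained, C2-OH lower face, C3-OTBS upper face | CC(C)(C)[Si](C)(C)O[C@H]1C=C[C@@H]2O[C@]2(COC(=O)c2ccccc2)[C@@H]1O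
F7 | step 4 | trans hydroxy 4-nitrobenzoate: (1R,6S)-2-bromo-6-hydroxycyclohex-2-en-1-yl 4-nitrobenzoate | O[C@H]1CCC=C(Br)[C@@H]1OC(=O)c1ccc(cc1)[N+](=O)[O-]
F8 | step 4 | mixed diester: (1R,6S)-6-acetoxy-2-bromocyclohex-2-en-1-yl 4-nitrobenzoate | CC(=O)O[C@H]1CCC=C(Br)[C@@H]1OC(=O)c1ccc(cc1)[N+](=O)[O-]
F9 | step 4 | C5 allylic bromide diester: (1R,6S)-6-acetoxy-2,4-dibromocyclohex-2-en-1-yl 4-nitrobenzoate (epimers at the CHBr carbon) | CC(=O)O[C@H]1CC(Br)C=C(Br)[C@@H]1OC(=O)c1ccc(cc1)[N+](=O)[O-]
F10 | step 4 | bromodiene diester: (1R,6S)-6-acetoxy-2-bromocyclohexa-2,4-dien-1-yl 4-nitrobenzoate | CC(=O)O[C@H]1C=CC=C(Br)[C@@H]1OC(=O)c1ccc(cc1)[N+](=O)[O-]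
F11 | step 4 | trans-bromodiene diol: (1S,2R)-3-bromocyclohexa-3,5-diene-1,2-diol | O[C@H]1C=CC=C(Br)[C@@H]1O
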